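**Retrosynthetic overview**

- Target 20 is the (7S,8R,8'R)-7-hydroxy-9,9'-epoxylignan. The strategy rests on its tetrahydrofuran ring: the ring oxygen sits between two unsubstituted CH2 groups (C9, C9'), and the other two ring carbons, C8 (bearing the carbinol C7) and C8' (bearing the 4-hydroxy-3-methoxybenzyl CH2, C7'), are trans. The ring is therefore a CH2–O–CH2 1,3-dipole laid across an (E)-C8=C8' alkene.
- Disconnections, backwards: C7–OH (CBS reduction of an aryl ketone); C7–aryl (aryllithium on a Weinreb amide); C8–C9 and C8'–C9' together ([3+2] cycloaddition of the parent carbonyl ylide to an N-enoyl oxazolidinone); C8=C8' (cross-metathesis of O-benzyl eugenol with an N-acryloyl oxazolidinone).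
- Only one ring is formed, the tetrahydrofuran, in step 5; both arenes are bought.
- Both phenols are carried as benzyl ethers, because an aryl silyl ether would be cleaved by CsF in the ring-forming step; they are removed together in the last step.

Key step: step 5

Assumption: without a chelating metal (CsF in MeCN) the N-enoyl imide is taken to react through its anti-s-cis conformer, with the ylide approaching opposite the C4 benzyl group; this calls for the (R)-auxiliary to reach the 3R,4R ring, and if the facial preference proves to be the reverse, (S)-4-benzyl-2-oxazolidinone is used in the same steps.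

**Route**

Step 1
Reactants: 1 eugenol
Product: 2 4-allyl-1-(benzyloxy)-2-methoxybenzene
Conditions: BnBr, K2CO3, DMF, rt
Reagents that add atoms: benzyl bromide, BrCc1ccccc1
Why: Williamson etherification of the phenoxide with a benzylic bromide is fast and clean, and the benzyl ether, unlike an aryl silyl ether, should withstand the fluoride of step 5 as well as the metathesis, organolithium and borane steps.

Step 2
Reactants: 3 (R)-4-benzyl-2-oxazolidinone
Product: 4 (R)-3-acryloyl-4-benzyloxazolidin-2-one
Conditions: n-BuLi, THF, −78 °C; then acryloyl chloride, −78 °C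
Reagents that add atoms: acryloyl chloride, C=CC(=O)Cl
Why: N-Acylation of the lithiated oxazolidinone by an acid chloride at −78 °C is the standard entry to N-enoyl imides, the low temperature holding back conjugate addition and polymerisation of the acryloyl unit; the auxiliary stereocentre is not touched.

Step 3
Reactants: 2 4-allyl-1-(benzyloxy)-2-methoxybenzene (2 equiv), 4 (R)-3-acryloyl-4-benzyloxazolidin-2-one
Product: 5 (R)-4-benzyl-3-[(E)-4-(4-benzyloxy-3-methoxyphenyl)but-2-enoyl]oxazolidin-2-one
Conditions: second-generation Grubbs catalyst RuCl2(=CHPh)(PCy3)(H2IMes) (5 mol %), 1,4-benzoquinone (10 mol %), CH2Cl2, 40 °C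
Reagents that add atoms: none
Why: Olefin cross-metathesis between a readily dimerising terminal allylarene (in excess) and an electron-poor acryloyl partner that does not homodimerise is selective for the cross product and should give the conjugated (E)-alkene under thermodynamic control, the quinone suppressing ruthenium hydride-induced double-bond migration.

Step 4
Reactants: 6 (trimethylsilyl)methanol
Product: 7 chloromethyl (trimethylsilyl)methyl ether
Conditions: (CH2O)n, HCl (g), 0 °C; dry over CaCl2, distil
Reagents that add atoms: paraformaldehyde (as formaldehyde), C=O; hydrogen chloride, Cl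
Why: Chloromethylation of an alcohol: the hemiformal formed with formaldehyde is converted by HCl into the α-chloro ether through the oxocarbenium ion, the usual preparation of chloromethyl ethers, and the C–Si bond is inert to dry HCl at 0 °C.

Step 5
Reactants: 5 (R)-4-benzyl-3-[(E)-4-(4-benzyloxy-3-methoxyphenyl)but-2-enoyl]oxazolidin-2-one, 7 chloromethyl (trimethylsilyl)methyl ether (3 equiv, added slowly)
Product: 9 (R)-4-benzyl-3-{[(3R,4R)-4-(4-benzyloxy-3-methoxybenzyl)tetrahydrofuran-3-yl]carbonyl}oxazolidin-2-one, via carbonyl ylide 8 (not isolated)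
Conditions: CsF (4 equiv), MeCN, rt; chromatography to remove the minor diastereomer
Reagents that add atoms: none
Why: Fluoride attacks silicon of 7 and chloride leaves (1,3-elimination), releasing the parent carbonyl ylide 8, a four-π-electron C–O–C dipole that adds to the Cα=Cβ bond of 5 in a concerted suprafacial [3+2] cycloaddition (nucleophilic ylide HOMO, imide-lowered alkene LUMO), forming C8–C9 and C8'–C9'. The closest known reaction type is the CsF-induced generation of this nonstabilised ylide from silylmethyl chloromethyl ethers and its addition to acrylates and fumarates, together with the analogous additions of nonstabilised azomethine ylides to N-enoyl oxazolidinones. The tetrahydrofuran is closed by intermolecular [3+2] annulation, both ring C–C bonds being made in the same event and the ring oxygen arriving with the dipole. C8 and C8' are set together: their trans relationship follows stereospecifically from the (E)-alkene, and their absolute sense from the auxiliary, whose C4 benzyl group screens one face of the anti-s-cis enoyl imide so that the ylide should add to the Cα-Si face and give the 3R,4R ring. The step needs π-facial selectivity, which without a chelating metal is expected to be moderate only, so the (3S,4S) diastereomer is removed at the imide stage; regiochemistry is no issue because the dipole is symmetrical. It also needs the ylide to be trapped faster than fluoride can shift the C8=C8' bond into conjugation with the arene, which is addressed by the excess of 7 and the low concentration of dissolved CsF.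

Step 6
Reactants: 9 (R)-4-benzyl-3-{[(3R,4R)-4-(4-benzyloxy-3-methoxybenzyl)tetrahydrofuran-3-yl]carbonyl}oxazolidin-2-one
Product: 11 (3R,4R)-4-(4-benzyloxy-3-methoxybenzyl)tetrahydrofuran-3-carboxylic acid, via peroxy acid 10 (not isolated)
Conditions: LiOH·H2O, 30 % aq. H2O2, THF–H2O 3:1, 0 °C; then aq. Na2SO3; then aq. HCl to pH 2
Reagents that add atoms: hydrogen peroxide, OO
Why: Evans hydroperoxide cleavage: the small, highly nucleophilic HOO− attacks the exocyclic acyl carbonyl even of an α-branched imide, the peroxy acid is reduced by sulfite and the auxiliary is recovered, while C8 is not at risk because the trans acid is the more stable epimer.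

Step 7
Reactants: 11 (3R,4R)-4-(4-benzyloxy-3-methoxybenzyl)tetrahydrofuran-3-carboxylic acid
Product: 13 (3R,4R)-4-(4-benzyloxy-3-methoxybenzyl)-N-methoxy-N-methyltetrahydrofuran-3-carboxamide, via acyl imidazole 12 (not isolated)
Conditions: 1,1'-carbonyldiimidazole, CH2Cl2, rt; then MeNH(OMe)·HCl, rt
Reagents that add atoms: N,O-dimethylhydroxylamine hydrochloride, CNOC.Cl
Why: Carboxyl activation with carbonyldiimidazole gives the acyl imidazole, which is aminolysed by N,O-dimethylhydroxylamine (Weinreb amide formation) under nearly neutral conditions that leave C8 and the benzyl ether alone.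

Step 8
Reactants: 14 4-bromo-2,6-dimethoxyphenol
Product: 15 2-(benzyloxy)-5-bromo-1,3-dimethoxybenzene
Conditions: BnBr, K2CO3, DMF, 50 °C
Reagents that add atoms: benzyl bromide, BrCc1ccccc1
Why: Williamson etherification, which proceeds also for the 2,6-disubstituted phenoxide with an unhindered benzylic bromide in DMF.

Step 9
Reactants: 15 2-(benzyloxy)-5-bromo-1,3-dimethoxybenzene, 13 (3R,4R)-4-(4-benzyloxy-3-methoxybenzyl)-N-methoxy-N-methyltetrahydrofuran-3-carboxamide
Product: 18 [(3R,4R)-4-(4-benzyloxy-3-methoxybenzyl)tetrahydrofuran-3-yl](4-benzyloxy-3,5-dimethoxyphenyl)methanone, via aryllithium 16 (not isolated), via lithium hemiaminal 17 (not isolated)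
Conditions: 15, n-BuLi, THF, −78 °C; then 13, −78 to −40 °C; then 1 M HCl
Reagents that add atoms: none
Why: Bromine–lithium exchange is faster than any attack on the benzyl ether at −78 °C, and the aryllithium adds only once to the Weinreb amide because the chelated tetrahedral lithium adduct survives until the acidic quench (Weinreb ketone synthesis), which also keeps C8 from enolising.

Step 10
Reactants: 18 [(3R,4R)-4-(4-benzyloxy-3-methoxybenzyl)tetrahydrofuran-3-yl](4-benzyloxy-3,5-dimethoxyphenyl)methanone
Product: 19 (S)-[(3R,4R)-4-(4-benzyloxy-3-methoxybenzyl)tetrahydrofuran-3-yl](4-benzyloxy-3,5-dimethoxyphenyl)methanol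
Conditions: (R)-2-methyl-CBS-oxazaborolidine [(R)-1-methyl-3,3-diphenyltetrahydro-1H,3H-pyrrolo[1,2-c][1,3,2]oxazaborole] (0.2–1.0 equiv), BH3·SMe2, THF, −20 °C; then MeOH
Reagents that add atoms: none
Why: Corey–Bakshi–Shibata reduction: with the aryl group as the large and ring carbon C8 as the small substituent, the (R)-catalyst should deliver hydride to the face that gives the 7S alcohol (mirror image of the (S)-catalyst/acetophenone case), and a Felkin–Anh reading of the C8 stereocentre (C8' anti to the incoming hydride) points to the same epimer, so reagent and substrate control should reinforce each other.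

Step 11
Reactants: 19 (S)-[(3R,4R)-4-(4-benzyloxy-3-methoxybenzyl)tetrahydrofuran-3-yl](4-benzyloxy-3,5-dimethoxyphenyl)methanol
Product: 20 (S)-(4-hydroxy-3,5-dimethoxyphenyl)[(3R,4R)-4-(4-hydroxy-3-methoxybenzyl)tetrahydrofuran-3-yl]methanol (CNP0307127.1)
Conditions: H2 (1 atm), Pd/C (palladium on carbon, 10 wt %), EtOAc, rt, stopped after uptake of 2 equiv H2
Reagents that add atoms: none
Why: Hydrogenolysis of aryl benzyl ethers over palladium in a neutral aprotic solvent is much faster than cleavage of a benzylic C–OH bond, so both phenols should be freed with C7–OH, the ring ether and all three stereocentres intact.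

**Compound list**

1 | eugenol | C=CCc1ccc(O)c(OC)c1 | starting material
2 | 4-allyl-1-(benzyloxy)-2-methoxybenzene | C=CCc1ccc(OCc2ccccc2)c(OC)c1 | intermediate
3 | (R)-4-benzyl-2-oxazolidinone | O=C1N[C@H](Cc2ccccc2)CO1 | starting material
4 | (R)-3-acryloyl-4-benzyloxazolidin-2-one | O=C1OC[C@@H](Cc2ccccc2)N1C(=O)C=C | intermediate
5 | (R)-4-benzyl-3-[(E)-4-(4-benzyloxy-3-methoxyphenyl)but-2-enoyl]oxazolidin-2-one | O=C1OC[C@@H](Cc2ccccc2)N1C(=O)/C=C/Cc1ccc(OCc2ccccc2)c(OC)c1 | intermediate
6 | (trimethylsilyl)methanol | C[Si](C)(C)CO | starting material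
7 | chloromethyl (trimethylsilyl)methyl ether | C[Si](C)(C)COCCl | intermediate
8 | parent carbonyl ylide (formaldehyde O-methylide) | C=[O+][CH2-] | intermediate
9 | (R)-4-benzyl-3-{[(3R,4R)-4-(4-benzyloxy-3-methoxybenzyl)tetrahydrofuran-3-yl]carbonyl}oxazolidin-2-one | O=C1OC[C@@H](Cc2ccccc2)N1C(=O)[C@H]1COC[C@@H]1Cc1ccc(OCc2ccccc2)c(OC)c1 | intermediate
10 | (3R,4R)-4-(4-benzyloxy-3-methoxybenzyl)tetrahydrofuran-3-carboperoxoic acid | OOC(=O)[C@H]1COC[C@@H]1Cc1ccc(OCc2ccccc2)c(OC)c1 | intermediate
11 | (3R,4R)-4-(4-benzyloxy-3-methoxybenzyl)tetrahydrofuran-3-carboxylic acid | OC(=O)[C@H]1COC[C@@H]1Cc1ccc(OCc2ccccc2)c(OC)c1 | intermediate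
12 | (1H-imidazol-1-yl)[(3R,4R)-4-(4-benzyloxy-3-methoxybenzyl)tetrahydrofuran-3-yl]methanone | O=C(n1ccnc1)[C@H]1COC[C@@H]1Cc1ccc(OCc2ccccc2)c(OC)c1 | intermediate
13 | (3R,4R)-4-(4-benzyloxy-3-methoxybenzyl)-N-methoxy-N-methyltetrahydrofuran-3-carboxamide | CON(C)C(=O)[C@H]1COC[C@@H]1Cc1ccc(OCc2ccccc2)c(OC)c1 | intermediate
14 | 4-bromo-2,6-dimethoxyphenol | COc1cc(Br)cc(OC)c1O | starting material
15 | 2-(benzyloxy)-5-bromo-1,3-dimethoxybenzene | COc1cc(Br)cc(OC)c1OCc1ccccc1 | intermediate
16 | (4-benzyloxy-3,5-dimethoxyphenyl)lithium | [Li]c1cc(OC)c(OCc2ccccc2)c(OC)c1 | intermediate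
17 | lithium hemiaminal from 13 and 16 (tetrahedral adduct, C7 configuration not defined) | [Li]OC(N(C)OC)(c1cc(OC)c(OCc2ccccc2)c(OC)c1)[C@H]1COC[C@@H]1Cc1ccc(OCc2ccccc2)c(OC)c1 | intermediate
18 | [(3R,4R)-4-(4-benzyloxy-3-methoxybenzyl)tetrahydrofuran-3-yl](4-benzyloxy-3,5-dimethoxyphenyl)methanone | O=C(c1cc(OC)c(OCc2ccccc2)c(OC)c1)[C@H]1COC[C@@H]1Cc1ccc(OCc2ccccc2)c(OC)c1 | intermediate
19 | (S)-[(3R,4R)-4-(4-benzyloxy-3-methoxybenzyl)tetrahydrofuran-3-yl](4-benzyloxy-3,5-dimethoxyphenyl)methanol | COc1cc(C[C@H]2COC[C@@H]2[C@H](O)c2cc(OC)c(OCc3ccccc3)c(OC)c2)ccc1OCc1ccccc1 | intermediate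
20 | (S)-(4-hydroxy-3,5-dimethoxyphenyl)[(3R,4R)-4-(4-hydroxy-3-methoxybenzyl)tetrahydrofuran-3-yl]methanol | COc1cc(C[C@H]2COC[C@@H]2[C@H](O)c2cc(OC)c(O)c(OC)c2)ccc1O | target

**Step count**

Total: 11 steps. Longest linear sequence: 8 steps (1, 3, 5, 6, 7, 9, 10, 11 from eugenol; equally 2, 3, 5, 6, 7, 9, 10, 11 from the auxiliary).

**Steps most likely to fail**

1. Step 5. Without chelation the remote benzyl group may discriminate the two alkene faces only weakly. Fluoride may also move the C8=C8' bond into conjugation with the arene by removing a doubly activated C7' proton. The ylide may also be lost by self-reaction before it meets a β-substituted dipolarophile. The fallback gives up auxiliary induction and secures absolute configuration by resolution on a less CH-acidic dipolarophile. It sets out from 2, which is cross-metathesised with methyl acrylate (second-generation Grubbs catalyst, CH2Cl2, 40 °C) to methyl (E)-4-(4-benzyloxy-3-methoxyphenyl)but-2-enoate F1. Cycloaddition of F1 with 7 and CsF in MeCN should give racemic trans-methyl 4-(4-benzyloxy-3-methoxybenzyl)tetrahydrofuran-3-carboxylate F2, trans again following from the (E)-alkene. Preparative chromatography on a chiral stationary phase should deliver methyl (3R,4R)-4-(4-benzyloxy-3-methoxybenzyl)tetrahydrofuran-3-carboxylate F3. Saponification (LiOH, THF–H2O, rt) brings the route back at acid 11.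

2. Step 11. The electron-rich benzylic C7–O bond may be hydrogenolysed along with the benzyl ethers, or may ionise on a trace of acid on the catalyst. The fallback moves the debenzylation ahead of the creation of C7 and finishes with a fluoride deprotection. It sets out from ketone 18, which is hydrogenolysed (H2, Pd/C, EtOAc) to [(3R,4R)-4-(4-hydroxy-3-methoxybenzyl)tetrahydrofuran-3-yl](4-hydroxy-3,5-dimethoxyphenyl)methanone F5. Silylation (TBSCl, imidazole, DMF) gives the bis(tert-butyldimethylsilyl) ether F6. The reduction of step 10 on F6 gives (S)-{(3R,4R)-4-[4-(tert-butyldimethylsilyloxy)-3-methoxybenzyl]tetrahydrofuran-3-yl}[4-(tert-butyldimethylsilyloxy)-3,5-dimethoxyphenyl]methanol F7. Desilylation with Bu4NF buffered with AcOH (THF, 0 °C) then arrives directly at 20.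

3. Step 10. The hindered α-branched aryl ketone may be poorly differentiated by the catalyst, or may react mainly by the uncatalysed pathway, leaving a mixture at C7. The fallback reverses the roles at C7, so that the aryl group rather than hydride is the nucleophile and the intrinsic facial bias of the C8 stereocentre acts in the opposite sense. It sets out from Weinreb amide 13, which is reduced (LiAlH4, THF, −78 °C) to (3R,4R)-4-(4-benzyloxy-3-methoxybenzyl)tetrahydrofuran-3-carbaldehyde F4. Addition of aryllithium 16 (from 15 and n-BuLi, THF, −78 °C) gives carbinol 19, where the route is rejoined. Whichever of the two sequences favours 7S is kept, and the unwanted epimer is returned to 18 by oxidation with MnO2.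

**Further compounds**

F1 | step 5 | methyl (E)-4-(4-benzyloxy-3-methoxyphenyl)but-2-enoate | COC(=O)/C=C/Cc1ccc(OCc2ccccc2)c(OC)c1
F2 | step 5 | racemic trans-methyl 4-(4-benzyloxy-3-methoxybenzyl)tetrahydrofuran-3-carboxylate (1:1 mixture of 3R,4R and 3S,4S) | COC(=O)[C@H]1COC[C@@H]1Cc1ccc(OCc2ccccc2)c(OC)c1.COC(=O)[C@@H]1COC[C@H]1Cc1ccc(OCc2ccccc2)c(OC)c1
F3 | step 5 | methyl (3R,4R)-4-(4-benzyloxy-3-methoxybenzyl)tetrahydrofuran-3-carboxylate | COC(=O)[C@H]1COC[C@@H]1Cc1ccc(OCc2ccccc2)c(OC)c1
F4 | step 10 | (3R,4R)-4-(4-benzyloxy-3-methoxybenzyl)tetrahydrofuran-3-carbaldehyde | O=C[C@H]1COC[C@@H]1Cc1ccc(OCc2ccccc2)c(OC)c1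
F5 | step 11 | [(3R,4R)-4-(4-hydroxy-3-methoxybenzyl)tetrahydrofuran-3-yl](4-hydroxy-3,5-dimethoxyphenyl)methanone | O=C(c1cc(OC)c(O)c(OC)c1)[C@H]1COC[C@@H]1Cc1ccc(O)c(OC)c1
F6 | step 11 | {(3R,4R)-4-[4-(tert-butyldimethylsilyloxy)-3-methoxybenzyl]tetrahydrofuran-3-yl}[4-(tert-butyldimethylsilyloxy)-3,5-dimethoxyphenyl]methanone | O=C(c1cc(OC)c(O[Si](C)(C)C(C)(C)C)c(OC)c1)[C@H]1COC[C@@H]1Cc1ccc(O[Si](C)(C)C(C)(C)C)c(OC)c1
F7 | step 11 | (S)-{(3R,4R)-4-[4-(tert-butyldimethylsilyloxy)-3-methoxybenzyl]tetrahydrofuran-3-yl}[4-(tert-butyldimethylsilyloxy)-3,5-dimethoxyphenyl]methanol | COc1cc(C[C@H]2COC[C@@H]2[C@H](O)c2cc(OC)c(O[Si](C)(C)C(C)(C)C)c(OC)c2)ccc1O[Si](C)(C)C(C)(C)C
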